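**Retrosynthetic overview**
1. Target 19 ⇐ 16 by acylation of the C8 hydroxyl with angelic anhydride and removal of the C9/C14 silylene.
2. 16 ⇐ bromo-enal 14: one cathodic, chromium-catalysed Barbier allylation/lactonisation makes the C6–C7 bond, the ten-membered carbocycle and the trans-fused α-methylene-γ-lactone together.
3. 14 ⇐ dialdehyde 11 ⇐ triol 9: Baylis–Hillman reaction and SN2' bromination at C7 after a double Swern oxidation (C6 enal, C7 aldehyde).
4. 9 ⇐ vinyl iodide 5 + aldehyde 6: Nozaki–Hiyama–Kishi coupling forms C9–C10. Iodide 5 comes from nerol, which supplies the Z-C4=C5 alkene; an iodo-Wittig reaction sets Z-C1=C10.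
5. Ring order: dioxasilinane protecting ring (step 6), then carbocycle and lactone in the same step (step 12).

Assumption: positions are given in germacrane numbering (C1–C15) of the target; (S)-glyceraldehyde acetonide 6 (made from L-ascorbic acid), methyl acrylate 12 and angelic anhydride 17 are bought.

**Step 1**
Reactants: 1 nerol
Product: 2 neryl triethylsilyl ether
Conditions: TESCl, imidazole, CH2Cl2, 0 °C
Reagents that add atoms: chlorotriethylsilane, CC[Si](Cl)(CC)CC
Why: Silyl ether formation on the primary allylic alcohol masks the future C6 oxygen for the hydride and chromium steps and leaves the bought Z-alkene (later C4=C5) untouched.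

**Step 2**
Reactants: 2 neryl triethylsilyl ether
Product: 3 (4Z)-4-methyl-6-(triethylsilyloxy)hex-4-enal
Conditions: O3, CH2Cl2–MeOH, −78 °C, Sudan Red 7B end-point; then Me2S, rt
Reagents that add atoms: ozone, [O-][O+]=O
Why: Chemoselective ozonolysis with reductive work-up, because the remote isopropylidene alkene is more electron-rich than the alkene next to the allylic silyloxy group and the dye end-point stops over-oxidation.

**Step 3**
Reactants: 3 (4Z)-4-methyl-6-(triethylsilyloxy)hex-4-enal
Product: 4 ethyl (2Z,6Z)-2-iodo-6-methyl-8-(triethylsilyloxy)octa-2,6-dienoate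
Conditions: Ph3P=CHCO2Et, NIS, CH2Cl2, −20 °C; then 3, rt
Reagents that add atoms: ethyl (triphenylphosphoranylidene)acetate, CCOC(=O)C=P(c1ccccc1)(c1ccccc1)c1ccccc1; N-iodosuccinimide, O=C1CCC(=O)N1I
Why: Tandem iodination–Wittig olefination, in which the iodinated stabilised ylide places the alkyl chain trans to the ester and so gives the (Z)-α-iodo enoate that fixes the later C1=C10 geometry.

**Step 4**
Reactants: 4 ethyl (2Z,6Z)-2-iodo-6-methyl-8-(triethylsilyloxy)octa-2,6-dienoate
Product: 5 (2Z,6Z)-2-iodo-6-methyl-8-(triethylsilyloxy)octa-2,6-dien-1-ol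
Conditions: iBu2AlH (2.2 equiv), CH2Cl2, −78 °C
Reagents that add atoms: none
Why: 1,2-Reduction of the unsaturated ester to the allylic alcohol (future C14–OH) with iBu2AlH leaves the vinyl iodide, the silyl ether and both alkene geometries intact.

**Step 5**
Reactants: 5 (2Z,6Z)-2-iodo-6-methyl-8-(triethylsilyloxy)octa-2,6-dien-1-ol, 6 (S)-2,2-dimethyl-1,3-dioxolane-4-carbaldehyde
Product: 7 (1R,2Z,6Z)-1-[(4S)-2,2-dimethyl-1,3-dioxolan-4-yl]-2-(hydroxymethyl)-6-methyl-8-(triethylsilyloxy)octa-2,6-dien-1-ol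
Conditions: CrCl2 (6 equiv), NiCl2 (1 mol %), DMSO, rt
Reagents that add atoms: none
Why: Nozaki–Hiyama–Kishi coupling, in which the alkenylchromium species adds with retention of alkene geometry and Felkin–Anh attack anti to the C8–O bond of the bought centre sets C9 as the anti (erythro) alcohol, typically about 3–5:1, with the minor epimer removed by chromatography.

**Step 6**
Reactants: 7 (1R,2Z,6Z)-1-[(4S)-2,2-dimethyl-1,3-dioxolan-4-yl]-2-(hydroxymethyl)-6-methyl-8-(triethylsilyloxy)octa-2,6-dien-1-ol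
Product: 8 (4R,5Z)-2,2-di-tert-butyl-4-[(4S)-2,2-dimethyl-1,3-dioxolan-4-yl]-5-[(4Z)-4-methyl-6-(triethylsilyloxy)hex-4-en-1-ylidene]-1,3,2-dioxasilinane
Conditions: tBu2Si(OTf)2, 2,6-lutidine, CH2Cl2, 0 °C
Reagents that add atoms: di-tert-butylsilyl bis(trifluoromethanesulfonate), CC(C)(C)[Si](OS(=O)(=O)C(F)(F)F)(OS(=O)(=O)C(F)(F)F)C(C)(C)C
Why: Silylene protection, the reagent being selective for 1,3-diols, ties the C9 and C14 hydroxyls into one acid-stable six-membered ring.

**Step 7**
Reactants: 8 (4R,5Z)-2,2-di-tert-butyl-4-[(4S)-2,2-dimethyl-1,3-dioxolan-4-yl]-5-[(4Z)-4-methyl-6-(triethylsilyloxy)hex-4-en-1-ylidene]-1,3,2-dioxasilinane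
Product: 9 (1S)-1-[(4R,5Z)-2,2-di-tert-butyl-5-[(4Z)-6-hydroxy-4-methylhex-4-en-1-ylidene]-1,3,2-dioxasilinan-4-yl]ethane-1,2-diol
Conditions: AcOH–THF–H2O (3:1:1), 40 °C
Reagents that add atoms: none
Why: Mild acid solvolysis removes the terminal isopropylidene acetal and the primary triethylsilyl ether, while the hindered di-tert-butylsilylene survives.

**Step 8**
Reactants: 9 (1S)-1-[(4R,5Z)-2,2-di-tert-butyl-5-[(4Z)-6-hydroxy-4-methylhex-4-en-1-ylidene]-1,3,2-dioxasilinan-4-yl]ethane-1,2-diol
Product: 10 tris(triethylsilyl) ether of triol 9 (C6–O, C7–O and C8–O silylated)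
Conditions: TESOTf, 2,6-lutidine, CH2Cl2, −78 → 0 °C
Reagents that add atoms: triethylsilyl trifluoromethanesulfonate, CC[Si](CC)(CC)OS(=O)(=O)C(F)(F)F
Why: Exhaustive silylation with the silyl triflate covers all three hydroxyls so that the two primary ethers can be oxidised selectively in the next step.

**Step 9**
Reactants: 10 tris(triethylsilyl) ether of triol 9
Product: 11 (2R)-2-[(4R,5Z)-2,2-di-tert-butyl-5-[(4Z)-4-methyl-6-oxohex-4-en-1-ylidene]-1,3,2-dioxasilinan-4-yl]-2-(triethylsilyloxy)acetaldehyde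
Conditions: (COCl)2, DMSO, CH2Cl2, −78 → −30 °C; then Et3N, −78 → 0 °C
Reagents that add atoms: none
Why: Swern oxidation converts primary triethylsilyl ethers directly into aldehydes and leaves the secondary C8 silyl ether alone, giving the Z-enal (C6) and the α-silyloxy aldehyde (C7) in one operation without epimerising C8 at low temperature.

**Step 10**
Reactants: 11 (2R)-2-[(4R,5Z)-2,2-di-tert-butyl-5-[(4Z)-4-methyl-6-oxohex-4-en-1-ylidene]-1,3,2-dioxasilinan-4-yl]-2-(triethylsilyloxy)acetaldehyde, 12 methyl acrylate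
Product: 13 methyl 2-[(2S)-2-[(4R,5Z)-2,2-di-tert-butyl-5-[(4Z)-4-methyl-6-oxohex-4-en-1-ylidene]-1,3,2-dioxasilinan-4-yl]-1-hydroxy-2-(triethylsilyloxy)ethyl]prop-2-enoate (both C7 carbinol epimers)
Conditions: DABCO (1 equiv), 12 (10 equiv), MeOH, rt, 48–72 h
Reagents that add atoms: none
Why: Morita–Baylis–Hillman reaction, in which the DABCO–acrylate zwitterion adds only to the non-conjugated α-silyloxy aldehyde because the β,β-disubstituted enal is too poor an electrophile; the new carbinol centre forms as a mixture that is erased in step 11.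

**Step 11**
Reactants: 13 methyl 2-[(2S)-2-[(4R,5Z)-2,2-di-tert-butyl-5-[(4Z)-4-methyl-6-oxohex-4-en-1-ylidene]-1,3,2-dioxasilinan-4-yl]-1-hydroxy-2-(triethylsilyloxy)ethyl]prop-2-enoate
Product: 14 methyl (2Z,4S)-2-(bromomethyl)-4-[(4R,5Z)-2,2-di-tert-butyl-5-[(4Z)-4-methyl-6-oxohex-4-en-1-ylidene]-1,3,2-dioxasilinan-4-yl]-4-(triethylsilyloxy)but-2-enoate
Conditions: NBS, Me2S, CH2Cl2, 0 °C → rt
Reagents that add atoms: N-bromosuccinimide, O=C1CCC(=O)N1Br
Why: Corey–Kim-type activation of the Baylis–Hillman alcohol and SN2' attack of bromide give the favoured (Z)-2-(bromomethyl)enoate by allylic transposition, removing the C7 carbinol centre.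

**Step 12**
Reactants: 14 methyl (2Z,4S)-2-(bromomethyl)-4-[(4R,5Z)-2,2-di-tert-butyl-5-[(4Z)-4-methyl-6-oxohex-4-en-1-ylidene]-1,3,2-dioxasilinan-4-yl]-4-(triethylsilyloxy)but-2-enoate
Product: 16 8β-hydroxy-9β,14-(di-tert-butylsilanediyldioxy)germacra-1(10)Z,4Z,11(13)-trien-12,6α-olide, via triethylsilyl-protected macrolactone 15 (not isolated)
Conditions: CrCl3 (20 mol %), TMSCl, Et4NBF4, DMF–THF, Al anode / carbon-felt cathode, undivided cell, 2 mA, 14 added over 12 h (2 mM), rt; then 1 M HCl–THF, 0 °C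
Reagents that add atoms: none
Why: Proposed new method: a cathodic chromium-catalysed Barbier macrocyclisation–lactonisation, in which the cathode keeps reducing CrCl3 to divalent chromium, which turns the activated allylic bromide by two one-electron transfers into an allylchromium species (trivalent chromium) at a potential too mild to reduce the enal or the bromide directly; slow addition keeps this species dilute so that it adds through a chair-like six-membered transition state to the tethered C6 aldehyde, the chromium alkoxide closes the γ-lactone on the methyl ester, TMSCl strips methoxide from the metal to turn the cycle over, and the acidic work-up cleaves the C8 silyl ether; the forming ten-membered ring is expected to favour the antiperiplanar C5–C6–C7–C8 arrangement (trans-fused lactone, 6α-O and 7α-H), and attack on the C7 face anti to the C8–C9 bond, with H-8 eclipsing the alkene (A1,3 strain) and the poorly leaving C8 silyloxy group outside, is expected to set both new centres relative to C8 and C9 as in the target; the closest known reactions are the stoichiometric CrCl2 Barbier lactonisations of 2-(bromomethyl)acrylates that close ten-membered germacranolide rings and the chromium-catalysed electroreductive Nozaki–Hiyama–Kishi couplings of organic halides with aldehydes.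

**Step 13**
Reactants: 16 8β-hydroxy-9β,14-(di-tert-butylsilanediyldioxy)germacra-1(10)Z,4Z,11(13)-trien-12,6α-olide, 17 angelic anhydride
Product: 18 8β-angeloyloxy-9β,14-(di-tert-butylsilanediyldioxy)germacra-1(10)Z,4Z,11(13)-trien-12,6α-olide
Conditions: 17 (3 equiv), Et3N, DMAP (0.2 equiv), CH2Cl2, 0 °C → rt
Reagents that add atoms: none
Why: DMAP-catalysed esterification of the only free hydroxyl with the symmetric anhydride under mild, short conditions keeps the Z-geometry of the angelate and touches no stereocentre.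

**Step 14**
Reactants: 18 8β-angeloyloxy-9β,14-(di-tert-butylsilanediyldioxy)germacra-1(10)Z,4Z,11(13)-trien-12,6α-olide
Product: 19 8β-angeloyloxy-9β,14-dihydroxygermacra-1(10)Z,4Z,11(13)-trien-12,6α-olide (CNP0276773.5)
Conditions: HF·pyridine, pyridine, THF, 0 °C
Reagents that add atoms: none
Why: Fluoride-mediated desilylation cleaves the silylene acetal and frees the C9 and C14 hydroxyls without harming the α-methylene lactone or the angelate.

**Compound list**
1 | nerol, (2Z)-3,7-dimethylocta-2,6-dien-1-ol | CC(C)=CCC/C(C)=C\CO | starting material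
2 | neryl triethylsilyl ether | CC(C)=CCC/C(C)=C\CO[Si](CC)(CC)CC | intermediate
3 | (4Z)-4-methyl-6-(triethylsilyloxy)hex-4-enal | O=CCC/C(C)=C\CO[Si](CC)(CC)CC | intermediate
4 | ethyl (2Z,6Z)-2-iodo-6-methyl-8-(triethylsilyloxy)octa-2,6-dienoate | CCOC(=O)/C(I)=C/CC/C(C)=C\CO[Si](CC)(CC)CC | intermediate
5 | (2Z,6Z)-2-iodo-6-methyl-8-(triethylsilyloxy)octa-2,6-dien-1-ol | OC/C(I)=C/CC/C(C)=C\CO[Si](CC)(CC)CC | intermediate
6 | (S)-2,2-dimethyl-1,3-dioxolane-4-carbaldehyde | O=C[C@@H]1COC(C)(C)O1 | starting material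
7 | (1R,2Z,6Z)-1-[(4S)-2,2-dimethyl-1,3-dioxolan-4-yl]-2-(hydroxymethyl)-6-methyl-8-(triethylsilyloxy)octa-2,6-dien-1-ol | CC[Si](CC)(CC)OC/C=C(/C)CC/C=C(/CO)[C@@H](O)[C@@H]1COC(C)(C)O1 | intermediate
8 | (4R,5Z)-2,2-di-tert-butyl-4-[(4S)-2,2-dimethyl-1,3-dioxolan-4-yl]-5-[(4Z)-4-methyl-6-(triethylsilyloxy)hex-4-en-1-ylidene]-1,3,2-dioxasilinane | CC[Si](CC)(CC)OC/C=C(/C)CC/C=C1/CO[Si](C(C)(C)C)(C(C)(C)C)O[C@H]1[C@@H]2COC(C)(C)O2 | intermediate
9 | (1S)-1-[(4R,5Z)-2,2-di-tert-butyl-5-[(4Z)-6-hydroxy-4-methylhex-4-en-1-ylidene]-1,3,2-dioxasilinan-4-yl]ethane-1,2-diol | OC/C=C(/C)CC/C=C1/CO[Si](C(C)(C)C)(C(C)(C)C)O[C@H]1[C@@H](O)CO | intermediate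
10 | tris(triethylsilyl) ether of 9 (C6–O, C7–O, C8–O) | CC[Si](CC)(CC)OC/C=C(/C)CC/C=C1/CO[Si](C(C)(C)C)(C(C)(C)C)O[C@H]1[C@@H](O[Si](CC)(CC)CC)CO[Si](CC)(CC)CC | intermediate
11 | (2R)-2-[(4R,5Z)-2,2-di-tert-butyl-5-[(4Z)-4-methyl-6-oxohex-4-en-1-ylidene]-1,3,2-dioxasilinan-4-yl]-2-(triethylsilyloxy)acetaldehyde | O=C/C=C(/C)CC/C=C1/CO[Si](C(C)(C)C)(C(C)(C)C)O[C@H]1[C@@H](O[Si](CC)(CC)CC)C=O | intermediate
12 | methyl acrylate | C=CC(=O)OC | starting material
13 | methyl 2-[(2S)-2-[(4R,5Z)-2,2-di-tert-butyl-5-[(4Z)-4-methyl-6-oxohex-4-en-1-ylidene]-1,3,2-dioxasilinan-4-yl]-1-hydroxy-2-(triethylsilyloxy)ethyl]prop-2-enoate, both carbinol epimers | O=C/C=C(/C)CC/C=C1/CO[Si](C(C)(C)C)(C(C)(C)C)O[C@H]1[C@@H](O[Si](CC)(CC)CC)C(O)C(=C)C(=O)OC | intermediate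
14 | methyl (2Z,4S)-2-(bromomethyl)-4-[(4R,5Z)-2,2-di-tert-butyl-5-[(4Z)-4-methyl-6-oxohex-4-en-1-ylidene]-1,3,2-dioxasilinan-4-yl]-4-(triethylsilyloxy)but-2-enoate | O=C/C=C(/C)CC/C=C1/CO[Si](C(C)(C)C)(C(C)(C)C)O[C@H]1[C@@H](O[Si](CC)(CC)CC)/C=C(\CBr)C(=O)OC | intermediate
15 | 8β-(triethylsilyloxy)-9β,14-(di-tert-butylsilanediyldioxy)germacra-1(10)Z,4Z,11(13)-trien-12,6α-olide | C=C1C(=O)O[C@@H]2/C=C(/C)CC/C=C3/CO[Si](C(C)(C)C)(C(C)(C)C)O[C@H]3[C@@H](O[Si](CC)(CC)CC)[C@@H]12 | intermediate
16 | 8β-hydroxy-9β,14-(di-tert-butylsilanediyldioxy)germacra-1(10)Z,4Z,11(13)-trien-12,6α-olide | C=C1C(=O)O[C@@H]2/C=C(/C)CC/C=C3/CO[Si](C(C)(C)C)(C(C)(C)C)O[C@H]3[C@@H](O)[C@@H]12 | intermediate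
17 | angelic anhydride, (Z)-2-methylbut-2-enoic anhydride | C/C=C(/C)C(=O)OC(=O)/C(C)=C\C | starting material
18 | 8β-angeloyloxy-9β,14-(di-tert-butylsilanediyldioxy)germacra-1(10)Z,4Z,11(13)-trien-12,6α-olide | C=C1C(=O)O[C@@H]2/C=C(/C)CC/C=C3/CO[Si](C(C)(C)C)(C(C)(C)C)O[C@H]3[C@@H](OC(=O)/C(C)=C\C)[C@@H]12 | intermediate
19 | 8β-angeloyloxy-9β,14-dihydroxygermacra-1(10)Z,4Z,11(13)-trien-12,6α-olide (6R,7S,8S,9R; CNP0276773.5) | C=C1C(=O)O[C@@H]2/C=C(/C)CC/C=C(/CO)[C@@H](O)[C@@H](OC(=O)/C(C)=C\C)[C@@H]12 | target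

**Step count**
Total steps: 14. Longest linear sequence: 14 (nerol 1 → 19; 6, 12 and 17 are bought). C8 is bought with 6, C9 is set in step 5 under its control, and C6 and C7 are set in step 12 under control of C8 and C9.

**Steps most likely to fail, with fallbacks**

Step 12 (the proposed new reaction). The mediated electrolysis may give oligomers, direct reduction of the enal, or the wrong lactone diastereomer. The fallback sets out from 14 and drops electrolysis, catalyst turnover and the silyl chloride. It runs the ring closure as the reagent-driven, thermal Nozaki–Hiyama-type Barbier macrocyclisation with excess CrCl2 (8 equiv) in DMF–THF, with 14 added by syringe pump to 2 mM. This stoichiometric organochromium chemistry is established for closing ten-membered germacranolide lactones. Lactone 15 is isolated this time, and its C8 silyl ether is cleaved in a separate operation (1 M HCl–THF, 0 °C), which rejoins the route at 16 (no new compound, F0).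

Step 10. The Baylis–Hillman reaction on the hindered α-silyloxy aldehyde is slow, and days of contact with DABCO may isomerise the Z-enal or erode C8. The fallback sets out from 11 and replaces amine catalysis by a stoichiometric vinylalumination. Hydroalumination of methyl propiolate with iBu2AlH and N-methylmorpholine N-oxide in THF gives [1-(methoxycarbonyl)vinyl]diisobutylaluminium, iBu2Al–C(=CH2)CO2Me. At −78 °C it should add faster to the more electrophilic α-silyloxy aldehyde than to the conjugated enal; this selectivity is expected, not proven. It gives 13 directly, where the route is rejoined (no new compound, F0).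

Step 13. Acylation of the hindered 8β-hydroxyl may be sluggish, and nucleophilic catalysis can isomerise the angelate to the tiglate. The fallback sets out from 16 and builds the Z-alkene on the molecule instead of transferring it. Esterification with 2-[bis(2,2,2-trifluoroethoxy)phosphoryl]propanoic acid (DCC, DMAP, CH2Cl2) gives 8β-[2-[bis(2,2,2-trifluoroethoxy)phosphoryl]propanoyloxy]-9β,14-(di-tert-butylsilanediyldioxy)germacra-1(10)Z,4Z,11(13)-trien-12,6α-olide F1. A Still–Gennari olefination with acetaldehyde (KN(SiMe3)2, 18-crown-6, THF, −78 °C) then gives the Z-configured 2-methylbut-2-enoate and rejoins the route at 18.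

Further compounds
F0 | step 10 | none | none
F0 | step 12 | none | none
F1 | step 13 | 8β-[2-[bis(2,2,2-trifluoroethoxy)phosphoryl]propanoyloxy]-9β,14-(di-tert-butylsilanediyldioxy)germacra-1(10)Z,4Z,11(13)-trien-12,6α-olide | C=C1C(=O)O[C@@H]2/C=C(/C)CC/C=C3/CO[Si](C(C)(C)C)(C(C)(C)C)O[C@H]3[C@@H](OC(=O)C(C)P(=O)(OCC(F)(F)F)OCC(F)(F)F)[C@@H]12
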